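**Retrosynthetic overview**

1. The target is the 6,8''-linked biflavone 7-O-methylagathisflavone. Ring C of unit 2 (the flavone joined through C8) is opened last, to a chalcone and then to an acetophenone on ring A of unit 2.
2. The route rests on ring A of unit 2: its axis carbon C8 lies between C8a–O1 and C7–OH, with C5–OH para to it. This 2-arylphloroglucinol pattern is latent in a 4-benzyloxy-6-(arylmethyl)-2-pyrone and is released by base-induced ring opening and Dieckmann reclosure.
3. The pyrone comes from the 6-acetic acid of unit 1 (the 7-methoxyflavone joined through C6) by C-acylation of a dioxinone dienolate, thermal acylketene lactonisation and O-benzylation.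
4. The acetic acid comes from a 5-O-allyl Claisen rearrangement on the unit 1 flavone and oxidative cleavage. That flavone is built from acetophenone 1 and aldehyde 2.
5. Order of ring formation: ring C of unit 1, then the 2-pyrone, then ring A of unit 2 (from the pyrone), then ring C of unit 2.

Key step: step 11

Assumption: the target SMILES fixes no configuration at the C6–C8'' axis and the molecule has no stereocentre, so the route is planned for the unresolved (racemic) atropisomers.

Abbreviation used in names: Fl = 5-(benzyloxy)-2-[4-(benzyloxy)phenyl]-7-methoxy-4-oxo-4H-chromen-6-yl, the protected unit 1 flavone bonded through C6.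

**Route**

Step 1
Reactants: 1 1-(2,6-dihydroxy-4-methoxyphenyl)ethanone; 2 4-(benzyloxy)benzaldehyde
Product: 3 (2E)-3-[4-(benzyloxy)phenyl]-1-(2,6-dihydroxy-4-methoxyphenyl)prop-2-en-1-one
Conditions: KOH (50% aq.), EtOH, rt
Reagents that add atoms: none
Why: Claisen–Schmidt aldol condensation of the only enolisable ketone with a non-enolisable aldehyde, in which E1cB dehydration should give the E-enone.

Step 2
Reactants: 3 (2E)-3-[4-(benzyloxy)phenyl]-1-(2,6-dihydroxy-4-methoxyphenyl)prop-2-en-1-one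
Product: 4 2-[4-(benzyloxy)phenyl]-5-hydroxy-7-methoxy-4H-chromen-4-one
Conditions: I2 (cat.), DMSO, 130 °C
Reagents that add atoms: none
Why: Iodine-catalysed oxidative cyclisation of a 2'-hydroxychalcone (oxa-Michael closure, α-iodination, loss of HI, DMSO as terminal oxidant); the two ortho hydroxyls are equivalent, so only one flavone can form, and material that has already ring-closed is dehydrogenated to the same product.

Step 3
Reactants: 4 2-[4-(benzyloxy)phenyl]-5-hydroxy-7-methoxy-4H-chromen-4-one; 5 allyl bromide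
Product: 6 5-(allyloxy)-2-[4-(benzyloxy)phenyl]-7-methoxy-4H-chromen-4-one
Conditions: K2CO3, DMF, 60 °C
Reagents that add atoms: none
Why: Williamson O-alkylation of the only free phenol; the chelated 5-OH needs carbonate in warm DMF but has no competitor.

Step 4
Reactants: 6 5-(allyloxy)-2-[4-(benzyloxy)phenyl]-7-methoxy-4H-chromen-4-one
Product: 7 6-allyl-2-[4-(benzyloxy)phenyl]-5-hydroxy-7-methoxy-4H-chromen-4-one
Conditions: N,N-diethylaniline, 200 °C
Reagents that add atoms: none
Why: Aromatic Claisen rearrangement, a [3,3] shift from O5 to C6, the only ortho carbon that bears hydrogen, followed by enolisation back to the chelated phenol, so the carbon substituent is placed at C6 without ambiguity.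

Step 5
Reactants: 7 6-allyl-2-[4-(benzyloxy)phenyl]-5-hydroxy-7-methoxy-4H-chromen-4-one
Product: 8 6-allyl-5-(benzyloxy)-2-[4-(benzyloxy)phenyl]-7-methoxy-4H-chromen-4-one (Fl–CH2CH=CH2)
Conditions: BnBr, K2CO3, Bu4NI (cat.), DMF, 80 °C
Reagents that add atoms: benzyl bromide, BrCc1ccccc1
Why: Williamson benzylation under forcing conditions caps the hindered chelated 5-OH, so that the aldehyde and acid made next cannot close onto it as lactol or lactone.

Step 6
Reactants: 8 6-allyl-5-(benzyloxy)-2-[4-(benzyloxy)phenyl]-7-methoxy-4H-chromen-4-one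
Product: 9 2-Fl-acetaldehyde (Fl–CH2–CHO)
Conditions: OsO4 (cat.), NaIO4, 2,6-lutidine, dioxane–H2O, rt
Reagents that add atoms: sodium periodate, [Na+].[O-]I(=O)(=O)=O; osmium tetroxide (catalytic oxygen carrier), O=[Os](=O)(=O)=O
Why: Lemieux–Johnson oxidation, in which OsO4 should dihydroxylate the terminal alkene much faster than the electron-poor C2=C3 bond of the flavone and periodate cleaves the diol.

Step 7
Reactants: 9 2-Fl-acetaldehyde
Product: 10 2-Fl-acetic acid (Fl–CH2–CO2H)
Conditions: NaClO2, NaH2PO4, 2-methyl-2-butene, t-BuOH–THF–H2O, 0 °C → rt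
Reagents that add atoms: sodium chlorite, [Na+].[O-]Cl=O
Why: Pinnick oxidation is selective for the aldehyde, and the alkene scavenger keeps hypochlorous acid away from the electron-rich rings.

Step 8
Reactants: 10 2-Fl-acetic acid; 11 2,2,6-trimethyl-4H-1,3-dioxin-4-one
Product: 13 6-(3-Fl-2-oxopropyl)-2,2-dimethyl-4H-1,3-dioxin-4-one, via acyl imidazolide 12 (not isolated)
Conditions: 1,1'-carbonyldiimidazole, THF, rt; then added to 11 (3.5 equiv)/LiN(SiMe3)2 (3.5 equiv), THF, −78 → −40 °C; aq. NH4Cl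
Reagents that add atoms: 1,1'-carbonyldiimidazole, O=C(n1ccnc1)n1ccnc1 (its imidazolyl group is carried in 12 only)
Why: Claisen-type C-acylation at the γ-carbon of the lithium dienolate of the dioxinone by an acyl imidazolide; excess dienolate covers the imidazole N–H and the acidic product, and at −78 °C the acyl imidazolide should be far more electrophilic than the 2-aryl-substituted chromone.

Step 9
Reactants: 13 6-(3-Fl-2-oxopropyl)-2,2-dimethyl-4H-1,3-dioxin-4-one
Product: 15 6-(Fl-methyl)-4-hydroxy-2H-pyran-2-one, via acylketene 14 (not isolated)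
Conditions: toluene, 110 °C
Reagents that add atoms: none
Why: Thermal retro-[4+2] loss of acetone from the dioxinone gives an acylketene that is trapped by the enol oxygen of the distal ketone to give the 4-hydroxy-2-pyrone; without base, C-cyclisation does not compete.

Step 10
Reactants: 15 6-(Fl-methyl)-4-hydroxy-2H-pyran-2-one
Product: 16 4-(benzyloxy)-6-(Fl-methyl)-2H-pyran-2-one
Conditions: BnOH, PPh3, DIAD, THF, 0 °C → rt
Reagents that add atoms: benzyl alcohol, OCc1ccccc1
Why: Mitsunobu O-alkylation of the acidic 4-hydroxy-2-pyrone (a vinylogous carboxylic acid) should place benzyl on O4 and avoid the C3-benzylation that benzyl halides and base can cause.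

Step 11
Reactants: 16 4-(benzyloxy)-6-(Fl-methyl)-2H-pyran-2-one
Product: 19 5-(benzyloxy)-2-[4-(benzyloxy)phenyl]-6-[4-(benzyloxy)-2,6-dihydroxyphenyl]-7-methoxy-4H-chromen-4-one, via ring-opened methyl hexenoate 17 (not isolated), via cyclohexenedione keto tautomer 18 (not isolated)
Conditions: Mg(OMe)2 (5 equiv), MeOH–THF, 65 °C, argon; then 1 M HCl, 0 °C
Reagents that add atoms: magnesium methoxide, [Mg+2].[O-]C.[O-]C (its methoxy group is carried in 17 only)
Why: Proposed new method: methoxide adds to the lactone carbonyl C2 and opens the pyrone to the (2E)-3-benzyloxy-5-oxo-6-arylhex-2-enoate 17, in which ester and ketone chain stay cis on the enol-ether double bond; reversible enolisation then puts the carbanion on the carbon bound to C6 of the unit 1 flavone, this carbon attacks the ester carbonyl, and loss of methoxide gives dione 18, which enolises at once to the magnesium phenolate of 19. The closest known reaction type is the Mg(OMe)2 recyclisation of 4-hydroxy-6-(2-oxoalkyl)-2-pyrones to acylphloroglucinols, a Claisen-type closure of the ring-opened polyketo ester; new here is that the nucleophile is an aryl-substituted ketone α-carbon and that O4 of the pyrone is an ether. Ring A of unit 2 closes by a 6-(enolendo)-exo-trig Dieckmann condensation that forms the bond between the future C8 and one of its two oxygen-bearing neighbours (C8a or the equivalent C7). No stereocentre is formed, and because the new 2,6-dihydroxyphenyl ring is symmetric the biaryl axis is not yet stereogenic. The step needs C-acylation to win over O-acylation and needs the benzyloxy group to stay on the vinylogous ester carbon: return to the pyrone is reversible under methoxide whereas the C-acylation product aromatises irreversibly, and attack at the lactone carbonyl should be faster than conjugate addition, after which the ring-opened dienolate is no longer electrophilic. Regiochemistry is fixed by the skeleton, since the benzyloxy oxygen must end para to the axis and the two new phenols beside the axis are equivalent.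

Step 12
Reactants: 19 5-(benzyloxy)-2-[4-(benzyloxy)phenyl]-6-[4-(benzyloxy)-2,6-dihydroxyphenyl]-7-methoxy-4H-chromen-4-one
Product: 20 6-[3-acetyl-4-(benzyloxy)-2,6-dihydroxyphenyl]-5-(benzyloxy)-2-[4-(benzyloxy)phenyl]-7-methoxy-4H-chromen-4-one
Conditions: Ac2O, BF3·OEt2, CH2Cl2, 0 °C → rt; then K2CO3, MeOH, rt
Reagents that add atoms: acetic anhydride, CC(=O)OC(C)=O
Why: Friedel–Crafts C-acetylation of the most electron-rich ring, whose only two open positions are equivalent (each between OH and OBn) and which is deactivated after the first acylation; the methanolysis returns any O-acetate to the phenol.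

Step 13
Reactants: 20 6-[3-acetyl-4-(benzyloxy)-2,6-dihydroxyphenyl]-5-(benzyloxy)-2-[4-(benzyloxy)phenyl]-7-methoxy-4H-chromen-4-one
Product: 21 6-[3-acetyl-4,6-bis(benzyloxy)-2-hydroxyphenyl]-5-(benzyloxy)-2-[4-(benzyloxy)phenyl]-7-methoxy-4H-chromen-4-one
Conditions: BnBr (1.1 equiv), K2CO3, acetone, 50 °C
Reagents that add atoms: benzyl bromide, BrCc1ccccc1
Why: Williamson benzylation of the more acidic phenol para to the acetyl group, which is not hydrogen-bonded, while the phenol chelated to the ketone stays free for the later ring closure.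

Step 14
Reactants: 21 6-[3-acetyl-4,6-bis(benzyloxy)-2-hydroxyphenyl]-5-(benzyloxy)-2-[4-(benzyloxy)phenyl]-7-methoxy-4H-chromen-4-one; 2 4-(benzyloxy)benzaldehyde
Product: 22 6-{4,6-bis(benzyloxy)-3-[(2E)-3-(4-benzyloxyphenyl)prop-2-enoyl]-2-hydroxyphenyl}-5-(benzyloxy)-2-[4-(benzyloxy)phenyl]-7-methoxy-4H-chromen-4-one
Conditions: KOH, EtOH–THF, rt
Reagents that add atoms: none
Why: Claisen–Schmidt condensation, which should proceed normally once the para oxygen is benzylated (no deactivating para-phenoxide) and give the E-enone by E1cB dehydration; room temperature spares the unit 1 pyranone.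

Step 15
Reactants: 22 6-{4,6-bis(benzyloxy)-3-[(2E)-3-(4-benzyloxyphenyl)prop-2-enoyl]-2-hydroxyphenyl}-5-(benzyloxy)-2-[4-(benzyloxy)phenyl]-7-methoxy-4H-chromen-4-one
Product: 23 5,5'',7''-tris(benzyloxy)-2,2''-bis[4-(benzyloxy)phenyl]-7-methoxy-6,8''-bi(4H-chromene)-4,4''-dione
Conditions: I2 (cat.), DMSO, 130 °C
Reagents that add atoms: none
Why: Iodine/DMSO oxidative cyclisation of the 2'-hydroxychalcone through the one free phenol, which sits beside the axis carbon, so ring C of unit 2 closes with the biaryl bond at C8''.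

Step 16
Reactants: 23 5,5'',7''-tris(benzyloxy)-2,2''-bis[4-(benzyloxy)phenyl]-7-methoxy-6,8''-bi(4H-chromene)-4,4''-dione
Product: 24 5,5'',7''-trihydroxy-2,2''-bis(4-hydroxyphenyl)-7-methoxy-6,8''-bi(4H-chromene)-4,4''-dione (target, 7-O-methylagathisflavone)
Conditions: BCl3, pentamethylbenzene, CH2Cl2, −78 → −20 °C; then H2O
Reagents that add atoms: none
Why: Lewis-acid debenzylation with pentamethylbenzene as benzyl-cation scavenger should cleave all five aryl benzyl ethers at low temperature, while the 7-methoxy group, not peri to a carbonyl, is not activated by chelation and should survive.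

**Compound list**

1 | 1-(2,6-dihydroxy-4-methoxyphenyl)ethanone | COc1cc(O)c(C(C)=O)c(O)c1 | starting material
2 | 4-(benzyloxy)benzaldehyde | O=Cc1ccc(OCc2ccccc2)cc1 | starting material
3 | (2E)-3-[4-(benzyloxy)phenyl]-1-(2,6-dihydroxy-4-methoxyphenyl)prop-2-en-1-one | COc1cc(O)c(C(=O)/C=C/c2ccc(OCc3ccccc3)cc2)c(O)c1 | intermediate
4 | 2-[4-(benzyloxy)phenyl]-5-hydroxy-7-methoxy-4H-chromen-4-one | COc1cc(O)c2c(=O)cc(-c3ccc(OCc4ccccc4)cc3)oc2c1 | intermediate
5 | allyl bromide (3-bromoprop-1-ene) | C=CCBr | starting material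
6 | 5-(allyloxy)-2-[4-(benzyloxy)phenyl]-7-methoxy-4H-chromen-4-one | C=CCOc1cc(OC)cc2oc(-c3ccc(OCc4ccccc4)cc3)cc(=O)c12 | intermediate
7 | 6-allyl-2-[4-(benzyloxy)phenyl]-5-hydroxy-7-methoxy-4H-chromen-4-one | C=CCc1c(OC)cc2oc(-c3ccc(OCc4ccccc4)cc3)cc(=O)c2c1O | intermediate
8 | 6-allyl-5-(benzyloxy)-2-[4-(benzyloxy)phenyl]-7-methoxy-4H-chromen-4-one | C=CCc1c(OC)cc2oc(-c3ccc(OCc4ccccc4)cc3)cc(=O)c2c1OCc1ccccc1 | intermediate
9 | 2-{5-(benzyloxy)-2-[4-(benzyloxy)phenyl]-7-methoxy-4-oxo-4H-chromen-6-yl}acetaldehyde | O=CCc1c(OC)cc2oc(-c3ccc(OCc4ccccc4)cc3)cc(=O)c2c1OCc1ccccc1 | intermediate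
10 | 2-{5-(benzyloxy)-2-[4-(benzyloxy)phenyl]-7-methoxy-4-oxo-4H-chromen-6-yl}acetic acid | OC(=O)Cc1c(OC)cc2oc(-c3ccc(OCc4ccccc4)cc3)cc(=O)c2c1OCc1ccccc1 | intermediate
11 | 2,2,6-trimethyl-4H-1,3-dioxin-4-one | CC1=CC(=O)OC(C)(C)O1 | starting material
12 | 2-{5-(benzyloxy)-2-[4-(benzyloxy)phenyl]-7-methoxy-4-oxo-4H-chromen-6-yl}-1-(1H-imidazol-1-yl)ethanone (acyl imidazolide, not isolated) | O=C(Cc1c(OC)cc2oc(-c3ccc(OCc4ccccc4)cc3)cc(=O)c2c1OCc1ccccc1)n1ccnc1 | intermediate
13 | 6-(3-{5-(benzyloxy)-2-[4-(benzyloxy)phenyl]-7-methoxy-4-oxo-4H-chromen-6-yl}-2-oxopropyl)-2,2-dimethyl-4H-1,3-dioxin-4-one | CC1(C)OC(=O)C=C(CC(=O)Cc2c(OC)cc3oc(-c4ccc(OCc5ccccc5)cc4)cc(=O)c3c2OCc2ccccc2)O1 | intermediate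
14 | 6-{5-(benzyloxy)-2-[4-(benzyloxy)phenyl]-7-methoxy-4-oxo-4H-chromen-6-yl}-3,5-dioxohex-1-en-1-one (acylketene, not isolated) | COc1cc2oc(-c3ccc(OCc4ccccc4)cc3)cc(=O)c2c(OCc2ccccc2)c1CC(=O)CC(=O)C=C=O | intermediate
15 | 6-({5-(benzyloxy)-2-[4-(benzyloxy)phenyl]-7-methoxy-4-oxo-4H-chromen-6-yl}methyl)-4-hydroxy-2H-pyran-2-one | COc1cc2oc(-c3ccc(OCc4ccccc4)cc3)cc(=O)c2c(OCc2ccccc2)c1Cc1cc(O)cc(=O)o1 | intermediate
16 | 4-(benzyloxy)-6-({5-(benzyloxy)-2-[4-(benzyloxy)phenyl]-7-methoxy-4-oxo-4H-chromen-6-yl}methyl)-2H-pyran-2-one | COc1cc2oc(-c3ccc(OCc4ccccc4)cc3)cc(=O)c2c(OCc2ccccc2)c1Cc1cc(OCc2ccccc2)cc(=O)o1 | intermediate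
17 | methyl (2E)-3-(benzyloxy)-6-{5-(benzyloxy)-2-[4-(benzyloxy)phenyl]-7-methoxy-4-oxo-4H-chromen-6-yl}-5-oxohex-2-enoate (not isolated) | COC(=O)/C=C(/OCc1ccccc1)CC(=O)Cc1c(OC)cc2oc(-c3ccc(OCc4ccccc4)cc3)cc(=O)c2c1OCc1ccccc1 | intermediate
18 | 5-(benzyloxy)-2-{5-(benzyloxy)-2-[4-(benzyloxy)phenyl]-7-methoxy-4-oxo-4H-chromen-6-yl}cyclohex-4-ene-1,3-dione (racemic, labile keto tautomer of 19, not isolated) | COc1cc2oc(-c3ccc(OCc4ccccc4)cc3)cc(=O)c2c(OCc2ccccc2)c1C1C(=O)CC(OCc2ccccc2)=CC1=O | intermediate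
19 | 5-(benzyloxy)-2-[4-(benzyloxy)phenyl]-6-[4-(benzyloxy)-2,6-dihydroxyphenyl]-7-methoxy-4H-chromen-4-one | COc1cc2oc(-c3ccc(OCc4ccccc4)cc3)cc(=O)c2c(OCc2ccccc2)c1-c1c(O)cc(OCc2ccccc2)cc1O | intermediate
20 | 6-[3-acetyl-4-(benzyloxy)-2,6-dihydroxyphenyl]-5-(benzyloxy)-2-[4-(benzyloxy)phenyl]-7-methoxy-4H-chromen-4-one (racemic axis) | COc1cc2oc(-c3ccc(OCc4ccccc4)cc3)cc(=O)c2c(OCc2ccccc2)c1-c1c(O)cc(OCc2ccccc2)c(C(C)=O)c1O | intermediate
21 | 6-[3-acetyl-4,6-bis(benzyloxy)-2-hydroxyphenyl]-5-(benzyloxy)-2-[4-(benzyloxy)phenyl]-7-methoxy-4H-chromen-4-one (racemic axis) | COc1cc2oc(-c3ccc(OCc4ccccc4)cc3)cc(=O)c2c(OCc2ccccc2)c1-c1c(OCc2ccccc2)cc(OCc2ccccc2)c(C(C)=O)c1O | intermediate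
22 | 6-{4,6-bis(benzyloxy)-3-[(2E)-3-(4-benzyloxyphenyl)prop-2-enoyl]-2-hydroxyphenyl}-5-(benzyloxy)-2-[4-(benzyloxy)phenyl]-7-methoxy-4H-chromen-4-one (racemic axis) | COc1cc2oc(-c3ccc(OCc4ccccc4)cc3)cc(=O)c2c(OCc2ccccc2)c1-c1c(OCc2ccccc2)cc(OCc2ccccc2)c(C(=O)/C=C/c2ccc(OCc3ccccc3)cc2)c1O | intermediate
23 | 5,5'',7''-tris(benzyloxy)-2,2''-bis[4-(benzyloxy)phenyl]-7-methoxy-6,8''-bi(4H-chromene)-4,4''-dione (racemic axis) | COc1cc2oc(-c3ccc(OCc4ccccc4)cc3)cc(=O)c2c(OCc2ccccc2)c1-c1c(OCc2ccccc2)cc(OCc2ccccc2)c2c(=O)cc(-c3ccc(OCc4ccccc4)cc3)oc12 | intermediate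
24 | 5,5'',7''-trihydroxy-2,2''-bis(4-hydroxyphenyl)-7-methoxy-6,8''-bi(4H-chromene)-4,4''-dione (7-O-methylagathisflavone, axis unresolved) | COc1cc2oc(-c3ccc(O)cc3)cc(=O)c2c(O)c1-c1c(O)cc(O)c2c(=O)cc(-c3ccc(O)cc3)oc12 | target

**Step count**

Total steps: 16. Longest linear sequence: 16 steps (1 → 24); aldehyde 2 enters twice, allyl bromide 5 and dioxinone 11 once each.

**Steps most likely to fail**

Step 11 (proposed new method). The ring-opened enoate may simply return to the pyrone by O-acylation, may exchange its benzyloxy group for methoxide by addition–elimination at the vinylogous ester carbon, or the hindered carbanion flanked by two ortho substituents may not reach the ester. The fallback attaches the symmetric ring by cross-coupling, using known chemistry, and sets out from flavone 4. Regioselective iodination ortho to the free 5-OH with benzyltrimethylammonium dichloroiodate and CaCO3 in CH2Cl2–MeOH would give 2-[4-(benzyloxy)phenyl]-5-hydroxy-6-iodo-7-methoxy-4H-chromen-4-one F1. Benzylation (BnBr, K2CO3, DMF, 80 °C) would give 5-(benzyloxy)-2-[4-(benzyloxy)phenyl]-6-iodo-7-methoxy-4H-chromen-4-one F2. Separately, purchasable 5-(benzyloxy)benzene-1,3-diol would be converted with MOMCl and i-Pr2NEt into 1-(benzyloxy)-3,5-bis(methoxymethoxy)benzene F3. Lithiation between the two methoxymethoxy groups (n-BuLi, THF, 0 °C) and quenching with B(OMe)3, then aqueous NH4Cl, would give [4-(benzyloxy)-2,6-bis(methoxymethoxy)phenyl]boronic acid F4. Suzuki–Miyaura coupling of F2 with F4 (Pd(OAc)2, SPhos, K3PO4, toluene–H2O, 100 °C) would give 5-(benzyloxy)-2-[4-(benzyloxy)phenyl]-6-[4-(benzyloxy)-2,6-bis(methoxymethoxy)phenyl]-7-methoxy-4H-chromen-4-one F5. HCl in MeOH–THF would then remove both methoxymethyl groups and the route is rejoined at compound 19.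

Step 8. Proton transfer from the acidic arylacetyl imidazolide to the dienolate may compete with C-acylation, and the dienolate may add in conjugate fashion to the chromone of unit 1. The fallback replaces the Claisen-type acylation by an aldol addition and oxidation and sets out from aldehyde 9. Dioxinone 11 would be converted (LDA, Me3SiCl, THF, −78 °C) into its silyl dienol ether [(2,2-dimethyl-6-methylene-6H-1,3-dioxin-4-yl)oxy]trimethylsilane F6. A vinylogous Mukaiyama aldol addition of F6 to 9 (BF3·OEt2, CH2Cl2, −78 °C) would give racemic 6-(3-Fl-2-hydroxypropyl)-2,2-dimethyl-4H-1,3-dioxin-4-one F7. Dess–Martin periodinane oxidation of F7 in CH2Cl2 would give the ketone, and the route is rejoined at compound 13.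

Step 12. O-acetylation in place of C-acetylation, a second acetylation, or Lewis-acid-induced loss of benzyl ethers (most easily the 5-O-benzyl group peri to the carbonyl of unit 1) may erode the step. The fallback introduces the acetyl group by halogenation and cross-coupling without a strong Lewis acid and sets out from compound 19. Mono-iodination of the resorcinol ring with N-iodosuccinimide (1 equiv, MeCN, 0 °C) would give 5-(benzyloxy)-2-[4-(benzyloxy)phenyl]-6-[4-(benzyloxy)-2,6-dihydroxy-3-iodophenyl]-7-methoxy-4H-chromen-4-one F8. Stille coupling with tributyl(1-ethoxyvinyl)stannane (Pd(PPh3)4, dioxane, 90 °C) would give the enol ether 5-(benzyloxy)-2-[4-(benzyloxy)phenyl]-6-[4-(benzyloxy)-3-(1-ethoxyvinyl)-2,6-dihydroxyphenyl]-7-methoxy-4H-chromen-4-one F9. Hydrolysis with 1 M HCl in THF would give the methyl ketone, and the route is rejoined at compound 20.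

**Further compounds**

F1 | step 11 | 2-[4-(benzyloxy)phenyl]-5-hydroxy-6-iodo-7-methoxy-4H-chromen-4-one | COc1cc2oc(-c3ccc(OCc4ccccc4)cc3)cc(=O)c2c(O)c1I
F2 | step 11 | 5-(benzyloxy)-2-[4-(benzyloxy)phenyl]-6-iodo-7-methoxy-4H-chromen-4-one | COc1cc2oc(-c3ccc(OCc4ccccc4)cc3)cc(=O)c2c(OCc2ccccc2)c1I
F3 | step 11 | 1-(benzyloxy)-3,5-bis(methoxymethoxy)benzene | COCOc1cc(OCOC)cc(OCc2ccccc2)c1
F4 | step 11 | [4-(benzyloxy)-2,6-bis(methoxymethoxy)phenyl]boronic acid | COCOc1cc(OCc2ccccc2)cc(OCOC)c1B(O)O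
F5 | step 11 | 5-(benzyloxy)-2-[4-(benzyloxy)phenyl]-6-[4-(benzyloxy)-2,6-bis(methoxymethoxy)phenyl]-7-methoxy-4H-chromen-4-one | COCOc1cc(OCc2ccccc2)cc(OCOC)c1-c1c(OC)cc2oc(-c3ccc(OCc4ccccc4)cc3)cc(=O)c2c1OCc1ccccc1
F6 | step 8 | [(2,2-dimethyl-6-methylene-6H-1,3-dioxin-4-yl)oxy]trimethylsilane | C=C1C=C(O[Si](C)(C)C)OC(C)(C)O1
F7 | step 8 | 6-(3-{5-(benzyloxy)-2-[4-(benzyloxy)phenyl]-7-methoxy-4-oxo-4H-chromen-6-yl}-2-hydroxypropyl)-2,2-dimethyl-4H-1,3-dioxin-4-one (racemic) | CC1(C)OC(=O)C=C(CC(O)Cc2c(OC)cc3oc(-c4ccc(OCc5ccccc5)cc4)cc(=O)c3c2OCc2ccccc2)O1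
F8 | step 12 | 5-(benzyloxy)-2-[4-(benzyloxy)phenyl]-6-[4-(benzyloxy)-2,6-dihydroxy-3-iodophenyl]-7-methoxy-4H-chromen-4-one | COc1cc2oc(-c3ccc(OCc4ccccc4)cc3)cc(=O)c2c(OCc2ccccc2)c1-c1c(O)cc(OCc2ccccc2)c(I)c1O
F9 | step 12 | 5-(benzyloxy)-2-[4-(benzyloxy)phenyl]-6-[4-(benzyloxy)-3-(1-ethoxyvinyl)-2,6-dihydroxyphenyl]-7-methoxy-4H-chromen-4-one | C=C(OCC)c1c(OCc2ccccc2)cc(O)c(-c2c(OC)cc3oc(-c4ccc(OCc5ccccc5)cc4)cc(=O)c3c2OCc2ccccc2)c1O
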